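## The problem

CNP0258430.2, compound 33, is a germacranolide in which an oxygen atom spans C3 and C10 of the ten-membered carbocycle C1–C10, so that C10, the C1 ketone, the C2=C3 alkene and this oxygen make up a furan-3-one ring. The carbocycle also carries a trans-fused α-methylene-γ-butyrolactone at C7/C8 built from C11, C12 and C13, a Z-trisubstituted C4=C5 alkene, and at C6 a (2S,3R)-2,3-dimethyloxirane-2-carboxylate. Three contiguous stereocentres, 6R, 7R and 8S, sit on one flank of the ring, while the quaternary carbinol centre 10R is insulated from them by the C9 methylene and the two oxirane centres lie on a separate fragment. C8 can direct C7 through the face of a butenolide and, through a cyclic allylation transition state, C6; nothing in the ring can direct C10 or the oxirane, which therefore have to come from the chiral pool and from a catalyst. The exocyclic acrylate, the glycidic ester, the vinylogous-ester furanone, the allylic C6 acyloxy group and the Z-alkene rule out strong base, hard nucleophiles, strong acid and dissolving metals in the late stages. The feature that opens the structure is the enol-ether oxygen: O10 and C3 are 1,4-related through the C1 carbonyl, so the furanone is the 5-endo cycloisomer of an α'-hydroxy ynone C10(OH)–C1(=O)–C2≡C3 embedded in the carbocycle, and the same alkyne offers the C1–C2 bond for ring closure by carbonyl addition.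

## Retrosynthesis

**33 ⇒ 32.** The enol-ether bond O–C3 is cut, which leads to the macrocyclic α'-hydroxy ynone 32. Cutting C1–C2 or C1–C10 of the furanone instead would demand aldol-type chemistry under base on the finished ring. The chosen cut removes one ring and no stereocentre, and the forward step is an isomerisation that needs only a carbophilic catalyst. That catalyst must steer O10 to C3 ahead of every other reaction of the ynone and the acrylate.

**32 ⇒ 31 ⇒ 30.** The ynone is traced to the propargylic carbinol 31, and the ring is opened at C1–C2 to the iodoalkyne aldehyde 30. C1–C2 is the one ring bond whose closure creates no stereocentre of consequence, because C1 is oxidised afterwards; closure at C5–C6 or C6–C7 would set C6 or C7 in a medium-ring cyclisation. The forward reaction is a chromium-mediated alkynyl addition that tolerates esters, lactone and oxirane, but it has to form a cyclic Z-enyne against strain.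

**30 ⇒ 29 ⇒ 28 ⇒ 27.** No skeletal bond is cut. The aldehyde of 30 comes from the primary alcohol of diol 29, the diol from the dioxolane 28, and the iodoalkyne of 28 from the silylalkyne 27. A single acetal thus masks O1 and O10 from the second step of the route up to this point, and the alkyne stays silylated until a base-free exchange.

**27 ⇒ 25 + 24.** The acyl–oxygen bond at C6 is cut. The oxirane stereocentres are remote from the ring, so epoxidation of an unsaturated ester after assembly would have no facial control. Acid 24 is therefore made as a single enantiomer and attached to the free C6 hydroxyl of 25.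

**25 ⇒ 14 + 20.** The C6–C7 bond is cut to the bromomethyl butenolide 14 and the Z-enynal 20. The neighbouring cut at C7–C8, a C8 aldehyde plus an acyclic bromomethylacrylate, would have to build the lactone and would rest on the syn/anti preference of an acyclic allylmetal, which does not dependably deliver the trans-lactone. With the lactone preformed, C8 shields one face of the allyl unit and so sets C7, and the ring fixes the allylmetal geometry and so sets C6. The precursors are a butenolide with one stereocentre on the ring and an achiral aldehyde. The forward reaction must be γ-selective and must add 1,2 to the enal.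

**14 ⇒ 13 ⇒ 12 ⇒ 11 ⇒ 9.** Bromide 14 comes from silyl ether 12 through alcohol 13. Butenolide 12 is opened at C11–C12 and C12–O8 to the Z-iodoallylic alcohol 11 by a carbonylative lactonisation, and 11 comes from the propargylic alcohol 9 by hydroxyl-directed hydroalumination and iodination. Ring formation by metathesis of a methacrylate followed by bromination would raise a regiochemical problem at the C8 hydrogen, which this sequence avoids.

**9 ⇒ 8 ⇒ 7 ⇒ 4 + 5, and 4 ⇒ 3 ⇒ 2 ⇒ 1.** C7–C8 is cut to aldehyde 4 and the propargyl silyl ether 5. C10 is quaternary and 1,3 to C8, so it cannot be trusted to control C8. C8 is therefore set by catalyst-controlled transfer hydrogenation of ynone 8, which is reached from the epimeric adducts 7. Aldehyde 4 lies three functional-group steps from (R)-citramalic acid 1, by way of triol 2 and acetal 3, and 1 supplies C10 in the correct configuration.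

**20 ⇒ 19 ⇒ 17 + 18, and 17 ⇒ 15.** The enynal is cut at C3–C4 to the Z-iodoalkenol 17 and the silylacetylene 18, with 19 as the coupled alcohol. The Z geometry of C4=C5 is fixed in the hydroalumination–iodination of but-2-yn-1-ol 15 and carried through a stereoretentive coupling.

**24 ⇒ 23 ⇒ 22 ⇒ 21.** The epoxy acid is traced to epoxy alcohol 23, made by asymmetric epoxidation of the allylic alcohol 22 from tiglic acid 21. The E geometry gives the cis-dimethyl oxirane and the tartrate sets the absolute configuration.

## Roads not taken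

**Alternative 1:** The cut is C9–C10. The open-chain precursor A1 carries a 2-methyl-3-silyloxyfuran at one end, which holds C10, C1, C2 and C3, and a methyl enol ether C8=C9 at the other. Anodic oxidation of A1 would ionise the enol ether, the furan carbon C10 would bond to C9, and the solvent alcohol would cap C8, giving the bicyclic furanone ketal A2.
- Merits: the ring, the furanone and the quaternary centre would all form in one metal-free step from an unstrained chain, and no cyclic alkyne is needed. In these respects this road is better than the chosen plan.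
- Weak points: C10 would be created during a ten-membered closure, with its nearest stereocentre C7 separated from it by the sp2 carbon C8. The electron-rich silyloxyfuran and the furan-conjugated diene of A1 are oxidised more easily than the enol ether. A2 still needs ketal hydrolysis, stereoselective reduction at C8 on a mobile ring, oxidation of C12, lactonisation, desilylation and acylation.
- Against this, the chosen plan takes C10 from the pool, sets C8 with a catalyst before any ring exists, and ends at 33 with the ring-bridging step.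

**Alternative 2:** The cut is C7–C11. Precursor A3 already contains the oxygen-bridged carbocycle, with a C6–C7 epoxide and a diethylphosphonoacetate on O8. Base would deprotonate the phosphonoacetate of A3, the carbon nucleophile would open the epoxide at C7 with inversion, and the γ-lactone would close with release of the C6 hydroxyl, giving the α-phosphono lactone A4. A Horner–Wadsworth–Emmons methylenation of A4 and acylation at O6 would follow.
- Merits: the methylene lactone appears last and is never exposed to earlier steps, which is better than the chosen plan. One step sets C7 and frees the right hydroxyl.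
- Weak points: the road presupposes A3, so the ring-forming problem is untouched, and three stereocentres would have to be set by substrate control on a flexible ring. C6 is allylic, so attack there, leading to a six-membered lactone, competes with attack at C7. The base would also meet the furanone.
- The chosen plan must carry the acrylate through eight steps. It answers this by using only neutral or weakly acidic reagents after step 17.

**Alternative 3:** The cut is C5–C6. Precursor A5 contains the finished furanone, a Z-alkenyl iodide at C5 and a C6 aldehyde on a lactone whose methylene is masked as a phenylthiomethyl group. CrCl2 with catalytic NiCl2 would insert into the carbon–iodine bond of A5, and the carbon–chromium bond so formed would add to the aldehyde, closing the ring as the bicyclic C6 carbinol A6.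
- Merits: the furanone can be made on an open chain, alkenylchromium closures of strained medium rings are well precedented, no cycloalkyne is involved, and the acrylate is masked. On ring strain and precedent this road is at least as good as the chosen plan.
- Weak points: C6 is created in the ring-closing step with only conformational control. The aldehyde of A5 has an acidic C7 hydrogen and the lactone oxygen in the β-position, so epimerisation or β-elimination threatens. A6 still needs acylation, sulfide oxidation and thermal sulfoxide elimination, the last two with the glycidic ester present.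
- The chosen plan sets C6 and C7 together in an intermolecular allylation with a predictable transition state and finishes at the target, at the price of closing a ring that contains an alkyne.

Key step: step 24

Assumption: locants C1–C13 are those of the germacrane skeleton as used under "The problem"; compounds 5 and 18 are taken as catalogue reagents.

## Route

Step 1
Reactants: 1 (R)-citramalic acid [(2R)-2-hydroxy-2-methylbutanedioic acid]
Product: 2 (2R)-2-methylbutane-1,2,4-triol
Conditions: BH3·SMe2, B(OMe)3, THF, 0 °C to rt; then MeOH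
Reagents that add atoms: none
Why: Borane reduction of both carboxylic acids to primary alcohols; the tertiary carbinol, the future C10, is not touched, so its configuration comes unchanged from the pool.

Step 2
Reactants: 2 (2R)-2-methylbutane-1,2,4-triol
Product: 3 2-[(4R)-2,2,4-trimethyl-1,3-dioxolan-4-yl]ethan-1-ol
Conditions: 2,2-dimethoxypropane, acetone, TsOH (cat.), rt
Reagents that add atoms: 2,2-dimethoxypropane, COC(C)(C)OC
Why: Thermodynamic acetalisation; the five-membered dioxolane across the 1,2-diol is favoured over the six-membered acetal, which would carry an axial methyl group, so only the hydroxyl on the future C8 stays free.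

Step 3
Reactants: 3 2-[(4R)-2,2,4-trimethyl-1,3-dioxolan-4-yl]ethan-1-ol
Product: 4 2-[(4R)-2,2,4-trimethyl-1,3-dioxolan-4-yl]acetaldehyde
Conditions: Dess–Martin periodinane, NaHCO3, CH2Cl2, 0 °C to rt
Reagents that add atoms: none
Why: Dess–Martin oxidation of a primary alcohol under buffered, non-basic conditions, which avoids β-elimination of the acetal oxygen from the aldehyde.

Step 4
Reactants: 4 2-[(4R)-2,2,4-trimethyl-1,3-dioxolan-4-yl]acetaldehyde; 5 tert-butyldimethyl(prop-2-yn-1-yloxy)silane
Product: 7 (2RS)-5-(tert-butyldimethylsilyloxy)-1-[(4R)-2,2,4-trimethyl-1,3-dioxolan-4-yl]pent-3-yn-2-ol (both C2 epimers), via lithium acetylide 6 (not isolated)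
Conditions: 5, n-BuLi, THF, −78 °C; then 4, −78 °C; aq NH4Cl
Reagents that add atoms: none
Why: 1,2-Addition of a lithium acetylide to the aldehyde forms C7–C8; the carbinol configuration is not controlled and need not be, because the next step oxidises it.

Step 5
Reactants: 7 (2RS)-5-(tert-butyldimethylsilyloxy)-1-[(4R)-2,2,4-trimethyl-1,3-dioxolan-4-yl]pent-3-yn-2-ol
Product: 8 5-(tert-butyldimethylsilyloxy)-1-[(4R)-2,2,4-trimethyl-1,3-dioxolan-4-yl]pent-3-yn-2-one
Conditions: Dess–Martin periodinane, NaHCO3, CH2Cl2, rt
Reagents that add atoms: none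
Why: Dess–Martin oxidation of a propargylic alcohol to the ynone under neutral conditions, so the β-alkoxy ketone does not eliminate.

Step 6
Reactants: 8 5-(tert-butyldimethylsilyloxy)-1-[(4R)-2,2,4-trimethyl-1,3-dioxolan-4-yl]pent-3-yn-2-one
Product: 9 (2S)-5-(tert-butyldimethylsilyloxy)-1-[(4R)-2,2,4-trimethyl-1,3-dioxolan-4-yl]pent-3-yn-2-ol
Conditions: Ru[(S,S)-TsNCH(Ph)CH(Ph)NH](p-cymene) (2 mol %), i-PrOH, rt
Reagents that add atoms: none
Why: Noyori asymmetric transfer hydrogenation of an α,β-acetylenic ketone; the alkynyl group takes the place that the aryl group takes with aryl ketones, so the (S,S) catalyst should deliver the 2S carbinol, the future C8, under catalyst control, independent of the remote C10 centre and without added base.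

Step 7
Reactants: 9 (2S)-5-(tert-butyldimethylsilyloxy)-1-[(4R)-2,2,4-trimethyl-1,3-dioxolan-4-yl]pent-3-yn-2-ol
Product: 11 (2S,3Z)-5-(tert-butyldimethylsilyloxy)-4-iodo-1-[(4R)-2,2,4-trimethyl-1,3-dioxolan-4-yl]pent-3-en-2-ol, via cyclic alkenylaluminate 10 (not isolated)
Conditions: NaAlH2(OCH2CH2OMe)2, THF, 0 °C to rt; EtOAc; then I2, −78 to 0 °C
Reagents that add atoms: iodine, II
Why: Hydroxyl-directed trans-hydroalumination of a propargylic alcohol places aluminium on the distal alkyne carbon, the future C11, cis to the carbinol, and iodinolysis with retention gives the Z-iodoalkene; the silyl ether oxygen is not bound to aluminium and cannot direct, and the cold iodine quench is applied before the alkenylaluminate can lose silyloxide.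

Step 8
Reactants: 11 (2S,3Z)-5-(tert-butyldimethylsilyloxy)-4-iodo-1-[(4R)-2,2,4-trimethyl-1,3-dioxolan-4-yl]pent-3-en-2-ol
Product: 12 (5S)-3-[(tert-butyldimethylsilyloxy)methyl]-5-{[(4R)-2,2,4-trimethyl-1,3-dioxolan-4-yl]methyl}furan-2(5H)-one
Conditions: PdCl2(PPh3)2 (5 mol %), CO (1 atm), K2CO3, THF, rt
Reagents that add atoms: carbon monoxide, [C-]#[O+]
Why: Carbonylative lactonisation; zerovalent palladium formed in the flask inserts into the carbon–iodine bond, carbon monoxide inserts, and the cis-disposed C8 hydroxyl captures the acylpalladium to close the butenolide and install C12 without touching C8.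

Step 9
Reactants: 12 (5S)-3-[(tert-butyldimethylsilyloxy)methyl]-5-{[(4R)-2,2,4-trimethyl-1,3-dioxolan-4-yl]methyl}furan-2(5H)-one
Product: 13 (5S)-3-(hydroxymethyl)-5-{[(4R)-2,2,4-trimethyl-1,3-dioxolan-4-yl]methyl}furan-2(5H)-one
Conditions: HF·pyridine, pyridine, THF, 0 °C to rt
Reagents that add atoms: none
Why: Buffered fluoride desilylation of a primary silyl ether; basic fluoride sources are avoided because the γ-hydrogen of the butenolide at C8 is acidic, and the acetal is stable to this medium.

Step 10
Reactants: 13 (5S)-3-(hydroxymethyl)-5-{[(4R)-2,2,4-trimethyl-1,3-dioxolan-4-yl]methyl}furan-2(5H)-one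
Product: 14 (5S)-3-(bromomethyl)-5-{[(4R)-2,2,4-trimethyl-1,3-dioxolan-4-yl]methyl}furan-2(5H)-one
Conditions: CBr4, PPh3, CH2Cl2, 0 °C
Reagents that add atoms: carbon tetrabromide, BrC(Br)(Br)Br
Why: Appel bromination of a primary allylic alcohol under neutral conditions; substitution takes place at the unhindered CH2 and leaves the acetal and the C8 centre alone.

Step 11
Reactants: 15 but-2-yn-1-ol
Product: 17 (2Z)-3-iodobut-2-en-1-ol, via cyclic alkenylaluminate 16 (not isolated)
Conditions: NaAlH2(OCH2CH2OMe)2, THF, 0 °C to rt; EtOAc; then I2, −78 °C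
Reagents that add atoms: iodine, II
Why: The same hydroxyl-directed trans-hydroalumination and iodinolysis as in step 7; iodine ends on the future C4 cis to the CH2OH group, which fixes the Z geometry of the later C4=C5 alkene.

Step 12
Reactants: 17 (2Z)-3-iodobut-2-en-1-ol; 18 ethynyltrimethylsilane
Product: 19 (2Z)-3-methyl-5-(trimethylsilyl)pent-2-en-4-yn-1-ol
Conditions: PdCl2(PPh3)2 (2 mol %), CuI (4 mol %), Et3N, THF, rt
Reagents that add atoms: none
Why: Sonogashira coupling of an alkenyl iodide proceeds with retention of alkene geometry, so C3 and C6 end up cis on C4=C5.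

Step 13
Reactants: 19 (2Z)-3-methyl-5-(trimethylsilyl)pent-2-en-4-yn-1-ol
Product: 20 (2Z)-3-methyl-5-(trimethylsilyl)pent-2-en-4-ynal
Conditions: activated MnO2, CH2Cl2, rt
Reagents that add atoms: none
Why: Heterogeneous MnO2 oxidation of an allylic alcohol under neutral conditions should keep the Z geometry; the enal is used without storage.

Step 14
Reactants: 21 tiglic acid [(2E)-2-methylbut-2-enoic acid]
Product: 22 (2E)-2-methylbut-2-en-1-ol
Conditions: LiAlH4, Et2O, 0 °C
Reagents that add atoms: none
Why: Hydride reduction of the acid to the allylic alcohol; 1,2-reduction is normal for this hindered α-methyl enoate and the E geometry is retained.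

Step 15
Reactants: 22 (2E)-2-methylbut-2-en-1-ol
Product: 23 [(2R,3R)-2,3-dimethyloxiran-2-yl]methanol
Conditions: Ti(Oi-Pr)4, D-(−)-diisopropyl tartrate, t-BuOOH, 4 Å molecular sieves, CH2Cl2, −20 °C
Reagents that add atoms: tert-butyl hydroperoxide, CC(C)(C)OO
Why: Sharpless asymmetric epoxidation; E-allylic alcohols give the 2S,3S epoxy alcohols with the L-(+)-tartrate, so the D-(−)-tartrate complex should deliver the 2R,3R enantiomer, and syn addition to the E alkene gives the cis-dimethyl oxirane.

Step 16
Reactants: 23 [(2R,3R)-2,3-dimethyloxiran-2-yl]methanol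
Product: 24 (2S,3R)-2,3-dimethyloxirane-2-carboxylic acid
Conditions: RuCl3·xH2O (cat.), NaIO4, EtOAc/MeCN/H2O, rt
Reagents that add atoms: water, O
Why: RuO4 generated in the flask oxidises the primary alcohol through the aldehyde hydrate to the acid without opening the oxirane; the descriptor at C2 changes from R to S only because the substituent priorities change.

Step 17
Reactants: 14 (5S)-3-(bromomethyl)-5-{[(4R)-2,2,4-trimethyl-1,3-dioxolan-4-yl]methyl}furan-2(5H)-one; 20 (2Z)-3-methyl-5-(trimethylsilyl)pent-2-en-4-ynal
Product: 25 (4S,5S)-4-[(1R,2Z)-1-hydroxy-3-methyl-5-(trimethylsilyl)pent-2-en-4-yn-1-yl]-3-methylidene-5-{[(4R)-2,2,4-trimethyl-1,3-dioxolan-4-yl]methyl}oxolan-2-one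
Conditions: indium powder, THF/H2O (1:1), rt
Reagents that add atoms: none
Why: Barbier allylation; the allylindium species from 14 should add through its γ-carbon C7 to the aldehyde carbonyl in a closed chair-like six-membered transition state, forming C6–C7 and the exocyclic methylene. Attack on the butenolide face anti to the C8 side chain sets C7 trans to C8, and because the ring locks the γ-substituent trans to the CH2–In group, the chair gives the anti C6/C7 relationship, that is 6R.

Step 18
Reactants: 25 (4S,5S)-4-[(1R,2Z)-1-hydroxy-3-methyl-5-(trimethylsilyl)pent-2-en-4-yn-1-yl]-3-methylidene-5-{[(4R)-2,2,4-trimethyl-1,3-dioxolan-4-yl]methyl}oxolan-2-one; 24 (2S,3R)-2,3-dimethyloxirane-2-carboxylic acid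
Product: 27 (1R,2Z)-3-methyl-1-[(2S,3R)-4-methylidene-5-oxo-2-{[(4R)-2,2,4-trimethyl-1,3-dioxolan-4-yl]methyl}oxolan-3-yl]-5-(trimethylsilyl)pent-2-en-4-yn-1-yl (2S,3R)-2,3-dimethyloxirane-2-carboxylate, via mixed anhydride 26 (not isolated)
Conditions: 24, 2,4,6-trichlorobenzoyl chloride, Et3N, THF, rt; then 25, DMAP, toluene, rt
Reagents that add atoms: none
Why: Yamaguchi esterification; DMAP transfers the aliphatic acyl group of the mixed anhydride to the hindered C6 hydroxyl, and O-acylation leaves C6 and both oxirane centres unchanged.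

Step 19
Reactants: 27 (1R,2Z)-3-methyl-1-[(2S,3R)-4-methylidene-5-oxo-2-{[(4R)-2,2,4-trimethyl-1,3-dioxolan-4-yl]methyl}oxolan-3-yl]-5-(trimethylsilyl)pent-2-en-4-yn-1-yl (2S,3R)-2,3-dimethyloxirane-2-carboxylate
Product: 28 (1R,2Z)-5-iodo-3-methyl-1-[(2S,3R)-4-methylidene-5-oxo-2-{[(4R)-2,2,4-trimethyl-1,3-dioxolan-4-yl]methyl}oxolan-3-yl]pent-2-en-4-yn-1-yl (2S,3R)-2,3-dimethyloxirane-2-carboxylate
Conditions: N-iodosuccinimide, AgNO3 (10 mol %), acetone, rt, dark
Reagents that add atoms: N-iodosuccinimide, O=C1CCC(=O)N1I
Why: Silver-catalysed iododesilylation of an alkynylsilane through a silver acetylide; no base is present, so the acrylate, the esters and the oxirane are left alone.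

Step 20
Reactants: 28 (1R,2Z)-5-iodo-3-methyl-1-[(2S,3R)-4-methylidene-5-oxo-2-{[(4R)-2,2,4-trimethyl-1,3-dioxolan-4-yl]methyl}oxolan-3-yl]pent-2-en-4-yn-1-yl (2S,3R)-2,3-dimethyloxirane-2-carboxylate
Product: 29 (1R,2Z)-1-{(2S,3R)-2-[(2R)-2,3-dihydroxy-2-methylpropyl]-4-methylidene-5-oxooxolan-3-yl}-5-iodo-3-methylpent-2-en-4-yn-1-yl (2S,3R)-2,3-dimethyloxirane-2-carboxylate
Conditions: AcOH/H2O/THF (3:1:1), 40 °C
Reagents that add atoms: none
Why: Acid hydrolysis of the dioxolane; the glycidic ester is deactivated towards acid-induced opening by its carboxyl group, and the methylene lactone and iodoalkyne are inert to aqueous acetic acid.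

Step 21
Reactants: 29 (1R,2Z)-1-{(2S,3R)-2-[(2R)-2,3-dihydroxy-2-methylpropyl]-4-methylidene-5-oxooxolan-3-yl}-5-iodo-3-methylpent-2-en-4-yn-1-yl (2S,3R)-2,3-dimethyloxirane-2-carboxylate
Product: 30 (1R,2Z)-1-{(2S,3R)-2-[(2R)-2-hydroxy-2-methyl-3-oxopropyl]-4-methylidene-5-oxooxolan-3-yl}-5-iodo-3-methylpent-2-en-4-yn-1-yl (2S,3R)-2,3-dimethyloxirane-2-carboxylate
Conditions: SO3·pyridine, DMSO, i-Pr2NEt, CH2Cl2, 0 °C
Reagents that add atoms: none
Why: Parikh–Doering oxidation; activated dimethyl sulfoxide oxidises only the primary alcohol, the tertiary C10 hydroxyl cannot react, and unlike periodate-type oxidants the reagent does not cleave the glycol.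

Step 22
Reactants: 30 (1R,2Z)-1-{(2S,3R)-2-[(2R)-2-hydroxy-2-methyl-3-oxopropyl]-4-methylidene-5-oxooxolan-3-yl}-5-iodo-3-methylpent-2-en-4-yn-1-yl (2S,3R)-2,3-dimethyloxirane-2-carboxylate
Product: 31 (6R,7R,8S,10R)-6-[(2S,3R)-2,3-dimethyloxirane-2-carbonyloxy]-1,10-dihydroxygermacra-4(Z),11(13)-dien-2-yn-12,8-olide (C1 epimers)
Conditions: CrCl2 (10 equiv), NiCl2 (cat.), degassed THF, 2 mM, slow addition of 30, rt
Reagents that add atoms: none
Why: Nozaki–Hiyama–Kishi reaction; divalent chromium converts the alkynyl iodide into an alkynyl species of trivalent chromium, which adds to the aldehyde and not to the esters, lactone or oxirane. High dilution favours closure of the ten-membered ring at C1–C2, and the uncontrolled C1 configuration is removed in the next step.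

Step 23
Reactants: 31 (6R,7R,8S,10R)-6-[(2S,3R)-2,3-dimethyloxirane-2-carbonyloxy]-1,10-dihydroxygermacra-4(Z),11(13)-dien-2-yn-12,8-olide (C1 epimers)
Product: 32 (6R,7R,8S,10R)-6-[(2S,3R)-2,3-dimethyloxirane-2-carbonyloxy]-10-hydroxy-1-oxogermacra-4(Z),11(13)-dien-2-yn-12,8-olide
Conditions: activated MnO2, CH2Cl2, rt
Reagents that add atoms: none
Why: MnO2 oxidises the activated propargylic carbinol to the ynone; the tertiary C10 hydroxyl cannot be oxidised and the neutral surface reagent leaves the other groups alone.

Step 24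
Reactants: 32 (6R,7R,8S,10R)-6-[(2S,3R)-2,3-dimethyloxirane-2-carbonyloxy]-10-hydroxy-1-oxogermacra-4(Z),11(13)-dien-2-yn-12,8-olide
Product: 33 CNP0258430.2 [(6R,7R,8S,10R)-6-[(2S,3R)-2,3-dimethyloxirane-2-carbonyloxy]-1-oxo-3,10-epoxygermacra-2,4(Z),11(13)-trien-12,8-olide]
Conditions: Ph3PAuNTf2 (5 mol %), CH2Cl2, rt
Reagents that add atoms: none
Why: The monovalent gold cation Ph3PAu+ coordinates the C2≡C3 alkyne of the ynone, and the tertiary C10 hydroxyl adds to C3 anti to gold to give an alkenylgold species at C2. Proton transfer from the oxonium ion and protodeauration at C2 release the furanone and regenerate the catalyst. The closest known reaction type is the gold-catalysed cycloisomerisation of acyclic α'-hydroxy ynones (2-hydroxyalk-4-yn-3-ones) to 3(2H)-furanones, used here across a ring. The one ring closed is the five-membered furanone, formed by a transannular 5-endo-dig closure that converts the ten-membered carbocycle into the oxygen-bridged bicycle. No stereocentre is created: C10 keeps the configuration drawn from 1, and C2 and C3 become sp2. The step requires attack of O10 at C3 in preference to external conjugate addition to the ynone or the acrylate and to activation of the oxirane or the C6 ester. The 1,4 relationship of O10 and C3 through the C1 carbonyl, the polarisation of the ynone towards C3, the non-nucleophilic NTf2 counter-ion and a dry non-nucleophilic solvent secure this. The glycidic ester and the acrylate are poor ligands for the soft gold centre, and closure relieves the strain of the cyclic enyne.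

## Compound list

1 | (R)-citramalic acid, (2R)-2-hydroxy-2-methylbutanedioic acid | OC(=O)C[C@@](C(=O)O)(C)O | starting material
2 | (2R)-2-methylbutane-1,2,4-triol | OCC[C@@](CO)(C)O | intermediate
3 | 2-[(4R)-2,2,4-trimethyl-1,3-dioxolan-4-yl]ethan-1-ol | OCC[C@@]1(COC(C)(C)O1)C | intermediate
4 | 2-[(4R)-2,2,4-trimethyl-1,3-dioxolan-4-yl]acetaldehyde | O=CC[C@@]1(COC(C)(C)O1)C | intermediate
5 | tert-butyldimethyl(prop-2-yn-1-yloxy)silane | C#CCO[Si](C)(C)C(C)(C)C | starting material
6 | [3-(tert-butyldimethylsilyloxy)prop-1-yn-1-yl]lithium | [Li]C#CCO[Si](C)(C)C(C)(C)C | intermediate (not isolated)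
7 | (2RS)-5-(tert-butyldimethylsilyloxy)-1-[(4R)-2,2,4-trimethyl-1,3-dioxolan-4-yl]pent-3-yn-2-ol, both C2 epimers | OC(C[C@@]1(COC(C)(C)O1)C)C#CCO[Si](C)(C)C(C)(C)C | intermediate
8 | 5-(tert-butyldimethylsilyloxy)-1-[(4R)-2,2,4-trimethyl-1,3-dioxolan-4-yl]pent-3-yn-2-one | O=C(C[C@@]1(COC(C)(C)O1)C)C#CCO[Si](C)(C)C(C)(C)C | intermediate
9 | (2S)-5-(tert-butyldimethylsilyloxy)-1-[(4R)-2,2,4-trimethyl-1,3-dioxolan-4-yl]pent-3-yn-2-ol | O[C@@H](C[C@@]1(COC(C)(C)O1)C)C#CCO[Si](C)(C)C(C)(C)C | intermediate
10 | sodium cyclic alkenylaluminate from 9: 2,2-bis(2-methoxyethoxy)-2,5-dihydro-1,2-oxaluminol-2-uide whose ring C5 is C8 (S) bearing the dioxolanylmethyl group and whose ring C3 is C11 bearing CH2OTBS | [Na+].COCCO[Al-]1(OCCOC)O[C@@H](C[C@@]2(COC(C)(C)O2)C)C=C1CO[Si](C)(C)C(C)(C)C | intermediate (not isolated)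
11 | (2S,3Z)-5-(tert-butyldimethylsilyloxy)-4-iodo-1-[(4R)-2,2,4-trimethyl-1,3-dioxolan-4-yl]pent-3-en-2-ol | O[C@@H](C[C@@]1(COC(C)(C)O1)C)/C=C(\I)CO[Si](C)(C)C(C)(C)C | intermediate
12 | (5S)-3-[(tert-butyldimethylsilyloxy)methyl]-5-{[(4R)-2,2,4-trimethyl-1,3-dioxolan-4-yl]methyl}furan-2(5H)-one | O=C1O[C@@H](C[C@@]2(COC(C)(C)O2)C)C=C1CO[Si](C)(C)C(C)(C)C | intermediate
13 | (5S)-3-(hydroxymethyl)-5-{[(4R)-2,2,4-trimethyl-1,3-dioxolan-4-yl]methyl}furan-2(5H)-one | O=C1O[C@@H](C[C@@]2(COC(C)(C)O2)C)C=C1CO | intermediate
14 | (5S)-3-(bromomethyl)-5-{[(4R)-2,2,4-trimethyl-1,3-dioxolan-4-yl]methyl}furan-2(5H)-one | O=C1O[C@@H](C[C@@]2(COC(C)(C)O2)C)C=C1CBr | intermediate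
15 | but-2-yn-1-ol | CC#CCO | starting material
16 | sodium cyclic alkenylaluminate from 15: 2,2-bis(2-methoxyethoxy)-3-methyl-2,5-dihydro-1,2-oxaluminol-2-uide | [Na+].COCCO[Al-]1(OCCOC)OCC=C1C | intermediate (not isolated)
17 | (2Z)-3-iodobut-2-en-1-ol | C/C(I)=C/CO | intermediate
18 | ethynyltrimethylsilane | C#C[Si](C)(C)C | starting material
19 | (2Z)-3-methyl-5-(trimethylsilyl)pent-2-en-4-yn-1-ol | C/C(C#C[Si](C)(C)C)=C/CO | intermediate
20 | (2Z)-3-methyl-5-(trimethylsilyl)pent-2-en-4-ynal | C/C(C#C[Si](C)(C)C)=C/C=O | intermediate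
21 | tiglic acid, (2E)-2-methylbut-2-enoic acid | C/C=C(\C)C(=O)O | starting material
22 | (2E)-2-methylbut-2-en-1-ol | C/C=C(\C)CO | intermediate
23 | [(2R,3R)-2,3-dimethyloxiran-2-yl]methanol | OC[C@@]1(C)O[C@@H]1C | intermediate
24 | (2S,3R)-2,3-dimethyloxirane-2-carboxylic acid | OC(=O)[C@@]1(C)O[C@@H]1C | intermediate
25 | (4S,5S)-4-[(1R,2Z)-1-hydroxy-3-methyl-5-(trimethylsilyl)pent-2-en-4-yn-1-yl]-3-methylidene-5-{[(4R)-2,2,4-trimethyl-1,3-dioxolan-4-yl]methyl}oxolan-2-one | C=C1C(=O)O[C@@H](C[C@@]2(COC(C)(C)O2)C)[C@@H]1[C@H](O)/C=C(/C)C#C[Si](C)(C)C | intermediate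
26 | (2S,3R)-2,3-dimethyloxirane-2-carboxylic 2,4,6-trichlorobenzoic anhydride | O=C(OC(=O)[C@@]1(C)O[C@@H]1C)c1c(Cl)cc(Cl)cc1Cl | intermediate (not isolated)
27 | (1R,2Z)-3-methyl-1-[(2S,3R)-4-methylidene-5-oxo-2-{[(4R)-2,2,4-trimethyl-1,3-dioxolan-4-yl]methyl}oxolan-3-yl]-5-(trimethylsilyl)pent-2-en-4-yn-1-yl (2S,3R)-2,3-dimethyloxirane-2-carboxylate | C=C1C(=O)O[C@@H](C[C@@]2(COC(C)(C)O2)C)[C@@H]1[C@H](OC(=O)[C@@]3(C)O[C@@H]3C)/C=C(/C)C#C[Si](C)(C)C | intermediate
28 | (1R,2Z)-5-iodo-3-methyl-1-[(2S,3R)-4-methylidene-5-oxo-2-{[(4R)-2,2,4-trimethyl-1,3-dioxolan-4-yl]methyl}oxolan-3-yl]pent-2-en-4-yn-1-yl (2S,3R)-2,3-dimethyloxirane-2-carboxylate | C=C1C(=O)O[C@@H](C[C@@]2(COC(C)(C)O2)C)[C@@H]1[C@H](OC(=O)[C@@]3(C)O[C@@H]3C)/C=C(/C)C#CI | intermediate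
29 | (1R,2Z)-1-{(2S,3R)-2-[(2R)-2,3-dihydroxy-2-methylpropyl]-4-methylidene-5-oxooxolan-3-yl}-5-iodo-3-methylpent-2-en-4-yn-1-yl (2S,3R)-2,3-dimethyloxirane-2-carboxylate | C=C1C(=O)O[C@@H](C[C@@](C)(O)CO)[C@@H]1[C@H](OC(=O)[C@@]3(C)O[C@@H]3C)/C=C(/C)C#CI | intermediate
30 | (1R,2Z)-1-{(2S,3R)-2-[(2R)-2-hydroxy-2-methyl-3-oxopropyl]-4-methylidene-5-oxooxolan-3-yl}-5-iodo-3-methylpent-2-en-4-yn-1-yl (2S,3R)-2,3-dimethyloxirane-2-carboxylate | C=C1C(=O)O[C@@H](C[C@@](C)(O)C=O)[C@@H]1[C@H](OC(=O)[C@@]3(C)O[C@@H]3C)/C=C(/C)C#CI | intermediate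
31 | (6R,7R,8S,10R)-6-[(2S,3R)-2,3-dimethyloxirane-2-carbonyloxy]-1,10-dihydroxygermacra-4(Z),11(13)-dien-2-yn-12,8-olide, C1 epimers | C=C1C(=O)O[C@H]2C[C@@](C)(O)C(O)C#C/C(C)=C\[C@@H](OC(=O)[C@@]3(C)O[C@@H]3C)[C@H]12 | intermediate
32 | (6R,7R,8S,10R)-6-[(2S,3R)-2,3-dimethyloxirane-2-carbonyloxy]-10-hydroxy-1-oxogermacra-4(Z),11(13)-dien-2-yn-12,8-olide | C=C1C(=O)O[C@H]2C[C@@](C)(O)C(=O)C#C/C(C)=C\[C@@H](OC(=O)[C@@]3(C)O[C@@H]3C)[C@H]12 | intermediate
33 | CNP0258430.2, (6R,7R,8S,10R)-6-[(2S,3R)-2,3-dimethyloxirane-2-carbonyloxy]-1-oxo-3,10-epoxygermacra-2,4(Z),11(13)-trien-12,8-olide | C=C1C(=O)O[C@H]2C[C@@]3(C)OC(=CC3=O)/C(C)=C\[C@@H](OC(=O)[C@@]3(C)O[C@@H]3C)[C@H]12 | target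

## Step count and risks

Total: 24 steps. Longest linear sequence: 18 steps, made up of steps 1–10 and 17–24. Steps 11–13 make the enynal 20 and steps 14–16 make the acid 24.

**Step 24 (key step).** The strained, doubly activated ynone may be consumed by intermolecular conjugate addition or oligomerisation, or gold may engage the enyne and its C6 ester, before the transannular O–C3 bond forms. The fallback reverses the order of oxidation and cyclisation and sets out from 31. The same catalyst, or AgOTf, is applied to the diol, whose alkyne is an electron-rich enyne and not a Michael acceptor. 5-endo addition of the C10 hydroxyl to C3 should give the bridged 1-hydroxy-2,3-dihydrofuran F1, which cannot aromatise because C10 is quaternary. Activated MnO2 then oxidises its allylic C1 carbinol to the furanone, which rejoins the route at 33.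

**Step 22.** Ring closure may lose to protodeiodination or intermolecular coupling because the cyclic Z-enyne is strained. The free α-hydroxy aldehyde may also undergo an α-ketol shift or self-condensation on the Lewis-acidic chromium salts. The fallback closes the ring on a silylated substrate and sets out from 29. TESOTf and 2,6-lutidine give the bis(triethylsilyl) ether F2. Swern conditions cleave and oxidise only the primary silyl ether, giving the α-silyloxy aldehyde F3, which cannot rearrange or chelate. CrCl2/NiCl2 closure gives the macrocyclic carbinol F4, Dess–Martin oxidation gives the silylated ynone F5, and HF·pyridine frees the tertiary hydroxyl to rejoin the route at 32.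

**Step 20.** Acid may open the oxirane or ionise the allylic C6 ester in competition with acetal hydrolysis. The fallback removes the acetal before the acid-sensitive ester is present and sets out from 25. Aqueous acetic acid gives the triol F6, and TBSCl/imidazole at low temperature silylates only the primary hydroxyl to give the primary silyl ether F7. Yamaguchi acylation with 24 at the C6 hydroxyl, the tertiary hydroxyl being unreactive, gives the ester F8, and N-iodosuccinimide/AgNO3 gives the iodoalkyne F9. Buffered HF·pyridine then removes the primary silyl group to rejoin the route at 29.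

**Step 17.** The closed transition state may be poorly organised in water, so that addition through the alternative arrangement gives the C6 epimer as a major product, and indium salts may isomerise the Z-enal. The fallback sets out from 14 and 20, accepts the epimeric outcome of the same allylation and corrects C6 in the acylation instead. The separated 6S alcohol F10 is esterified with acid 24 under Mitsunobu conditions (PPh3, diisopropyl azodicarboxylate, THF, 0 °C), which inverts C6 and acylates it in one operation, rejoining the route at 27.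

## Further compounds

F1 | step 24 | (6R,7R,8S,10R)-6-[(2S,3R)-2,3-dimethyloxirane-2-carbonyloxy]-1-hydroxy-3,10-epoxygermacra-2,4(Z),11(13)-trien-12,8-olide, C1 epimers | C=C1C(=O)O[C@H]2C[C@@]3(C)OC(=CC3O)/C(C)=C\[C@@H](OC(=O)[C@@]4(C)O[C@@H]4C)[C@H]12
F2 | step 22 | bis(triethylsilyl) ether of diol 29, O1 and O10 silylated | C=C1C(=O)O[C@@H](C[C@@](C)(O[Si](CC)(CC)CC)CO[Si](CC)(CC)CC)[C@@H]1[C@H](OC(=O)[C@@]3(C)O[C@@H]3C)/C=C(/C)C#CI
F3 | step 22 | 10-O-triethylsilyl ether of aldehyde 30 | C=C1C(=O)O[C@@H](C[C@@](C)(O[Si](CC)(CC)CC)C=O)[C@@H]1[C@H](OC(=O)[C@@]3(C)O[C@@H]3C)/C=C(/C)C#CI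
F4 | step 22 | 10-O-triethylsilyl ether of macrocyclic diol 31, C1 epimers | C=C1C(=O)O[C@H]2C[C@@](C)(O[Si](CC)(CC)CC)C(O)C#C/C(C)=C\[C@@H](OC(=O)[C@@]3(C)O[C@@H]3C)[C@H]12
F5 | step 22 | 10-O-triethylsilyl ether of ynone 32 | C=C1C(=O)O[C@H]2C[C@@](C)(O[Si](CC)(CC)CC)C(=O)C#C/C(C)=C\[C@@H](OC(=O)[C@@]3(C)O[C@@H]3C)[C@H]12
F6 | step 20 | (4S,5S)-5-[(2R)-2,3-dihydroxy-2-methylpropyl]-4-[(1R,2Z)-1-hydroxy-3-methyl-5-(trimethylsilyl)pent-2-en-4-yn-1-yl]-3-methylideneoxolan-2-one | C=C1C(=O)O[C@@H](C[C@@](C)(O)CO)[C@@H]1[C@H](O)/C=C(/C)C#C[Si](C)(C)C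
F7 | step 20 | primary tert-butyldimethylsilyl ether of triol F6 | C=C1C(=O)O[C@@H](C[C@@](C)(O)CO[Si](C)(C)C(C)(C)C)[C@@H]1[C@H](O)/C=C(/C)C#C[Si](C)(C)C
F8 | step 20 | C6 (2S,3R)-2,3-dimethyloxirane-2-carboxylate of F7 | C=C1C(=O)O[C@@H](C[C@@](C)(O)CO[Si](C)(C)C(C)(C)C)[C@@H]1[C@H](OC(=O)[C@@]3(C)O[C@@H]3C)/C=C(/C)C#C[Si](C)(C)C
F9 | step 20 | iodoalkyne from F8, the primary tert-butyldimethylsilyl ether of diol 29 | C=C1C(=O)O[C@@H](C[C@@](C)(O)CO[Si](C)(C)C(C)(C)C)[C@@H]1[C@H](OC(=O)[C@@]3(C)O[C@@H]3C)/C=C(/C)C#CI
F10 | step 17 | (4S,5S)-4-[(1S,2Z)-1-hydroxy-3-methyl-5-(trimethylsilyl)pent-2-en-4-yn-1-yl]-3-methylidene-5-{[(4R)-2,2,4-trimethyl-1,3-dioxolan-4-yl]methyl}oxolan-2-one, the C6 epimer of 25 | C=C1C(=O)O[C@@H](C[C@@]2(COC(C)(C)O2)C)[C@@H]1[C@@H](O)/C=C(/C)C#C[Si](C)(C)C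
A1 | alternative 1 | open-chain 2-methyl-3-(triisopropylsilyloxy)furan carrying the C4–C9 chain with a C8=C9 methyl enol ether | C=C(CO[Si](C)(C)C(C)(C)C)[C@H](C(OC)=C)[C@H](O[Si](C)(C)C(C)(C)C)/C=C(C)\c1cc(O[Si](C(C)C)(C(C)C)C(C)C)c(C)o1
A2 | alternative 1 | bicyclic furanone with C8 dimethyl ketal | C=C(CO[Si](C)(C)C(C)(C)C)[C@H]1[C@H](O[Si](C)(C)C(C)(C)C)/C=C(C)\C2=CC(=O)[C@@](C)(CC1(OC)OC)O2
A3 | alternative 2 | bicyclic furanone 6,7-epoxide with O8 diethylphosphonoacetate | CCOP(=O)(OCC)CC(=O)O[C@H]1C[C@@]2(C)OC(=CC2=O)/C(C)=C\[C@H]3O[C@@H]13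
A4 | alternative 2 | α-diethylphosphono lactone with free C6 hydroxyl | CCOP(=O)(OCC)[C@H]1C(=O)O[C@H]2C[C@@]3(C)OC(=CC3=O)/C(C)=C\[C@@H](O)[C@H]12
A5 | alternative 3 | furanone Z-alkenyl iodide with C6 aldehyde on the phenylthiomethyl lactone | c1ccccc1SC[C@H]1C(=O)O[C@@H](C[C@@]2(C)OC(=CC2=O)/C(C)=C\I)[C@@H]1C=O
A6 | alternative 3 | bicyclic C6 carbinol with phenylthiomethyl lactone | c1ccccc1SC[C@H]1C(=O)O[C@H]2C[C@@]3(C)OC(=CC3=O)/C(C)=C\[C@@H](O)[C@H]12
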